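The earlier runs and the new flask were generated by integration for an exercise, noise included.

The north run, with 2.2 µM of X at 20 °C, still reads 0% G at 1.33 min and 4% at 3.00 min. The south-west run, with 11 µM of X at 35 °C, already reads 4% at 12.0 s. The new flasks stand at the south-west temperature and differ in [X].

| setting | north | south-west | beta | theta | alpha | delta | zeta | eta |
|---|---|---|---|---|---|---|---|---|
| E | 11 mM | 11 mM | 11 mM | 11 mM | 11 mM | 11 mM | 11 mM | 11 mM |
| X | 2.2 µM | 11 µM | 1.5 µM | 3.0 µM | 5.5 µM | 8.0 µM | 2.0 µM | 4.0 µM |
| temperature | 20 °C | 35 °C | 35 °C | 35 °C | 35 °C | 35 °C | 35 °C | 35 °C |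
| remark | run made earlier | run made earlier |  |  |  |  |  |  |
| time |  |  | 3.0 min | 3.0 min | 3.0 min | 3.0 min | 3.0 min | 3.0 min |

north run (percent of the E charged): time / min: G / % = 0.333: 0; 0.500: 0; 1.33: 0; 3.00: 4

south-west run (percent of the E charged): time / s: G / % = 12.0: 4; 30.0: 9; 60.0: 20; 90.0: 23

(scatter of a reading: 1.5 percentage points)

- all flasks from highest to lowest amount of G, in percent of the E charged, at 3.0 min (beta / theta / alpha / delta / zeta / eta)
- the amount of G, in percent of the E charged of the flask you put first, at 3.0 min
- the amount of G, in percent of the E charged of the flask you put last, at 3.0 min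

A silent start in one run and a prompt start in the other look contradictory. But a straight line from the origin to the last north reading stands at 1.77% at 1.33 min, and a reading scatters by 1.5 percentage points, so the north run does not prove a lag.

X returns with each G in the steps under discussion, so the reckoning here takes E to fall as a pseudo-first-order species, at a rate proportional to the charged [X]. The south-west readings at 60.0 s and 90.0 s together give κ = 0.0176 /µM/min, the fall in the logarithm of remaining E per unit of [X] and of time. As a check, κ gives 3.80% for the earliest south-west reading, which reads 4%.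

With E, temperature and time equal, this reckoning ranks the flasks by [X]. Delta has the highest [X] and reckons to 34.5%. Beta has the lowest and reckons to 7.62%.

The forecast gives delta > alpha > eta > theta > zeta > beta, with delta at 33% (27% to 39%) and beta at 7% (4.5% to 9%). It reads the north run as a lag and judges that “A lag of a few seconds would cost little”. The reckoning above takes no lag off and stands higher than the forecast for delta and for beta.

The flasks come out as delta > alpha > eta > theta > zeta > beta, with delta at 34.5% and beta at 7.00%.

    E + X ⇌ Q (K = 39.0 /M, k = 2400 /M/s, Ea = 40.0 kJ/mol, ΔH = −51.0 kJ/mol)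
    Q ⇌ L (K = 11.7, k = 28.5 /s, Ea = 73.0 kJ/mol, ΔH = −25.0 kJ/mol)
    L → X + G (k = 6.75 /s, Ea = 81.0 kJ/mol)
    (constants at 35 °C)

In beta, the forward half-life of Q towards L is 0.024 s at 3.00 min, and that of X towards Q is 0.027 s at 1.49 min, both far shorter than the run of 3.0 min. At 3.00 min, beta makes Q at 1.00 times the rate at which it uses Q up, each step taken net, a quasi-steady state, with the catalyst standing as X 45.0%, L 41.6% and Q 13.4%. For a neighbour of beta charged with 0.380 µM of X, κ gives 1.99%, and that flask holds 1.79% G.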